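## Retrosynthetic overview

- Both 2,2-dimethylchroman rings are disconnected first: each pyran C–C and C–O bond goes back to isoprene, leaving a stereodefined alkylidene-bridged bis(acylphloroglucinol) with one free ring position per arene.
- The bridge is disconnected next into an acylphloroglucinol o-quinone methide (stored as its sulfone) and phlorisobutyrophenone; a catalyst-controlled conjugate addition sets the bridging centre.
- The sulfone comes from the (R)-2-methylbutanoyl phloroglucinol, 6-methylheptanal and 4-methylbenzenesulfinic acid; both acylphloroglucinols come from phloroglucinol by Friedel–Crafts acylation, the α-centre being bought.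
- Ring order: the two benzene rings are bought as phloroglucinol; the two pyran rings are formed last, together, in one flask, by C-prenylation and cyclisation onto a phenol oxygen, the way the plant is thought to build them.

Assumption: the SMILES is read as (R) at the bridging carbon and (R) at C-2 of the 2-methylbutanoyl group; (R)-2-methylbutanoic acid (≥98% ee) and 6-methylheptanal are taken as catalogue chemicals.

## Route

Step 1
Reactants: 1 phloroglucinol (benzene-1,3,5-triol); 2 (R)-2-methylbutanoic acid
Product: 4 (2R)-2-methyl-1-(2,4,6-trihydroxyphenyl)butan-1-one, via (R)-2-methylbutanoyl chloride 3 (not isolated)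
Conditions: (COCl)2, cat. DMF, CH2Cl2, 0 °C to rt; then 1, AlCl3 (4 equiv), PhNO2/CH2Cl2, 0 °C to rt; ice/1 M HCl
Reagents that add atoms: none
Why: Friedel–Crafts acylation: the acid chloride is made without base (no ketene pathway) and acylates the AlCl3-complexed triol once, the ketone product being deactivated, so the bought (R)-α-centre is carried through unchanged.

Step 2
Reactants: 4 (2R)-2-methyl-1-(2,4,6-trihydroxyphenyl)butan-1-one; 5 6-methylheptanal
Product: 7 (2R)-2-methyl-1-{2,4,6-trihydroxy-3-[6-methyl-1-(4-methylbenzenesulfonyl)heptyl]phenyl}butan-1-one as a mixture of epimers at the sulfonyl carbon, via benzylic carbinol 6 (not isolated)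
Conditions: 4 (2 equiv), 5 (1 equiv), 4-MeC6H4SO2H (1.5 equiv), EtOAc, 0 °C to rt
Reagents that add atoms: 4-methylbenzenesulfinic acid, Cc1ccc(cc1)S(=O)O
Why: Three-component sulfonylalkylation (Mannich-type): acid-catalysed hydroxyalkylation of the arene by the aldehyde gives carbinol 6, which in the acidic medium ionises with loss of water to an oxygen-stabilised benzylic cation that the sulfinic acid captures at sulfur (SN1 substitution) to give a bench-stable sulfone; the sulfonyl-bearing centre forms as both epimers and is erased in step 4.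

Step 3
Reactants: 1 phloroglucinol; 8 isobutyryl chloride (2-methylpropanoyl chloride)
Product: 9 2-methyl-1-(2,4,6-trihydroxyphenyl)propan-1-one (phlorisobutyrophenone)
Conditions: AlCl3 (4 equiv), PhNO2/CH2Cl2, 0 °C to rt; ice/1 M HCl
Reagents that add atoms: none
Why: Friedel–Crafts mono-acylation as in step 1; no stereocentre is formed.

Step 4
Reactants: 7 the sulfone from step 2; 9 phlorisobutyrophenone
Product: 11 (2R)-2-methyl-1-{2,4,6-trihydroxy-3-[(1R)-6-methyl-1-[2,4,6-trihydroxy-3-(2-methylpropanoyl)phenyl]heptyl]phenyl}butan-1-one, via o-quinone methide 10 (not isolated)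
Conditions: quinine-derived squaramide [3,5-(CF3)2C6H3NH–C4O2–NH-(9-deoxy-epi-quinin-9-yl)] (10 mol%), solid NaHCO3 (2 equiv), 9 (3 equiv), CH2Cl2/MTBE (5:1), −20 °C; cold 1 M HCl wash
Reagents that add atoms: none
Why: Proposed new method: the quinuclidine of the catalyst removes a phenolic proton of 7 to expel sulfinate (E1cB), the squaramide N–H pair then holds the carbonyl of the neutral o-quinone methide 10 while the quinuclidinium hydrogen-bonds phenol 9, so that C-alkylation (conjugate, Friedel–Crafts-type addition, the laboratory counterpart of the dimerisation thought to occur in the plant) takes place on one face of the alkylidene and the bridge is set (R) under catalyst control, the remote α-centre having no influence; the closest known reaction type is the squaramide-catalysed addition of 2-naphthols to o-quinone methides released from 2-(1-tosylalkyl)phenols, and the sense of induction is read by HPLC on the first run, the quinidine-derived pseudoenantiomer being used if the (S)-bridge predominates.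

Step 5
Reactants: 11 the bridged dimer from step 4; 12 isoprene (2-methylbuta-1,3-diene)
Product: 14 (2R)-1-{6-[(1R)-1-[5,7-dihydroxy-2,2-dimethyl-8-(2-methylpropanoyl)-3,4-dihydro-2H-chromen-6-yl]-6-methylheptyl]-5,7-dihydroxy-2,2-dimethyl-3,4-dihydro-2H-chromen-8-yl}-2-methylbutan-1-one, via bis(C-prenyl) dimer 13 (not isolated)
Conditions: isoprene (10 equiv), 85% H3PO4, toluene, 30 °C
Reagents that add atoms: isoprene (the second molecule taken up; one enters each arene), C=CC(C)=C
Why: Friedel–Crafts prenylation by protonated isoprene at the single free, doubly oxygen-flanked carbon of each ring takes up two molecules of isoprene and gives 13, whose prenyl groups close by Markovnikov hydroalkoxylation onto the ketone-flanked phenol (the chelating carbonyl relays the proton, while the oxygen para to the acyl group is the least basic and is tied up in hydrogen bonds across the bridge), the phenol–isoprene chroman annulation known for monomeric phloroacylophenones; no stereocentre is formed, and the weak acid at 30 °C is chosen so that the bridge and the α-keto centre are not ionised or enolised.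

## Compound list

1 | phloroglucinol (benzene-1,3,5-triol) | Oc1cc(O)cc(O)c1 | starting material
2 | (R)-2-methylbutanoic acid | CC[C@@H](C)C(=O)O | starting material
3 | (R)-2-methylbutanoyl chloride | CC[C@@H](C)C(=O)Cl | intermediate
4 | (2R)-2-methyl-1-(2,4,6-trihydroxyphenyl)butan-1-one | CC[C@@H](C)C(=O)c1c(O)cc(O)cc1O | intermediate
5 | 6-methylheptanal | CC(C)CCCCC=O | starting material
6 | benzylic carbinol: (2R)-1-[2,4,6-trihydroxy-3-(1-hydroxy-6-methylheptyl)phenyl]-2-methylbutan-1-one (both epimers at the carbinol carbon) | CC[C@@H](C)C(=O)c1c(O)cc(O)c(C(O)CCCCC(C)C)c1O | intermediate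
7 | (2R)-2-methyl-1-{2,4,6-trihydroxy-3-[6-methyl-1-(4-methylbenzenesulfonyl)heptyl]phenyl}butan-1-one (both epimers at the sulfonyl carbon) | CC[C@@H](C)C(=O)c1c(O)cc(O)c(C(CCCCC(C)C)S(=O)(=O)c2ccc(C)cc2)c1O | intermediate
8 | isobutyryl chloride (2-methylpropanoyl chloride) | CC(C)C(=O)Cl | starting material
9 | 2-methyl-1-(2,4,6-trihydroxyphenyl)propan-1-one (phlorisobutyrophenone) | CC(C)C(=O)c1c(O)cc(O)cc1O | intermediate
10 | o-quinone methide: 3,5-dihydroxy-2-[(2R)-2-methylbutanoyl]-6-(6-methylheptylidene)cyclohexa-2,4-dien-1-one (one tautomer drawn, alkene geometry not defined) | CC[C@@H](C)C(=O)C1=C(O)C=C(O)C(=CCCCCC(C)C)C1=O | intermediate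
11 | (2R)-2-methyl-1-{2,4,6-trihydroxy-3-[(1R)-6-methyl-1-[2,4,6-trihydroxy-3-(2-methylpropanoyl)phenyl]heptyl]phenyl}butan-1-one | CC[C@@H](C)C(=O)c1c(O)cc(O)c([C@H](CCCCC(C)C)c2c(O)cc(O)c(C(=O)C(C)C)c2O)c1O | intermediate
12 | isoprene (2-methylbuta-1,3-diene) | C=CC(C)=C | starting material
13 | bis(C-prenyl) dimer: (2R)-2-methyl-1-{2,4,6-trihydroxy-3-(3-methylbut-2-en-1-yl)-5-[(1R)-6-methyl-1-[2,4,6-trihydroxy-3-(3-methylbut-2-en-1-yl)-5-(2-methylpropanoyl)phenyl]heptyl]phenyl}butan-1-one | CC[C@@H](C)C(=O)c1c(O)c(CC=C(C)C)c(O)c([C@H](CCCCC(C)C)c2c(O)c(CC=C(C)C)c(O)c(C(=O)C(C)C)c2O)c1O | intermediate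
14 | (2R)-1-{6-[(1R)-1-[5,7-dihydroxy-2,2-dimethyl-8-(2-methylpropanoyl)-3,4-dihydro-2H-chromen-6-yl]-6-methylheptyl]-5,7-dihydroxy-2,2-dimethyl-3,4-dihydro-2H-chromen-8-yl}-2-methylbutan-1-one (CNP0287681.1) | CC[C@@H](C)C(=O)c1c(O)c([C@H](CCCCC(C)C)c2c(O)c3c(c(C(=O)C(C)C)c2O)OC(C)(C)CC3)c(O)c2c1OC(C)(C)CC2 | target

## Step count and risks

Total step count: 5. Longest linear sequence: 4 steps (1 → 4 → 7 → 11 → 14, steps 1, 2, 4 and 5).

The three steps most likely to fail:

**Step 5 (twofold chroman annulation on the dimer).** Each prenyl group can close onto the acyl-flanked oxygen (wanted) or onto the bridge-flanked oxygen, so up to four ring-closure isomers are possible. The doubly benzylic bridge can also ionise in acid (retro-Friedel–Crafts), which would epimerise it and scramble the halves, and isoprene can oligomerise. The fallback closes the rings before the bridge is made and sets out from 9 and 4. Each is annulated with isoprene/85% H3PO4, and the 8-acyl chromans are separated from their 6-acyl isomers on silica. This gives 1-(5,7-dihydroxy-2,2-dimethyl-3,4-dihydro-2H-chromen-8-yl)-2-methylpropan-1-one F1 and (2R)-1-(5,7-dihydroxy-2,2-dimethyl-3,4-dihydro-2H-chromen-8-yl)-2-methylbutan-1-one F2. F2, 5 and 4-MeC6H4SO2H then give the C-6 sulfone (2R)-1-{5,7-dihydroxy-2,2-dimethyl-6-[6-methyl-1-(4-methylbenzenesulfonyl)heptyl]-3,4-dihydro-2H-chromen-8-yl}-2-methylbutan-1-one F3. Under the conditions of step 4, F3 releases the chroman o-quinone methide 5-hydroxy-2,2-dimethyl-8-[(2R)-2-methylbutanoyl]-6-(6-methylheptylidene)-3,4-dihydro-2H-chromen-7(6H)-one F4, which F1 attacks at its only free ring carbon. This comes back to the route at 14, with no acid used after the bridge is set.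

**Step 4 (catalyst-controlled bridge formation).** Facial control with an acylphloroglucinol nucleophile and a polyhydroxylated o-quinone methide is unprecedented. An uncatalysed phenolate addition, over-alkylation of the free ring positions, or base-induced retro-addition could each erode the diastereomer ratio. The fallback gives up catalyst control and sets out from 7 and 9. They are joined with i-Pr2NEt in CH2Cl2 at 0 °C to a roughly 1:1 mixture of 11 and its bridge epimer (2R)-2-methyl-1-{2,4,6-trihydroxy-3-[(1S)-6-methyl-1-[2,4,6-trihydroxy-3-(2-methylpropanoyl)phenyl]heptyl]phenyl}butan-1-one F5. Because the (R)-acyl centre makes the two products diastereomers, they are separated by preparative HPLC on amylose tris(3,5-dimethylphenylcarbamate), and the route resumes at 11.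

**Step 2 (three-component sulfone formation).** Arene 4 can trap the benzylic cation formed from carbinol 6 faster than the sulfinic acid does (alkylidene-bridged homodimer), and its second free position can react again. The fallback sets out from 4. A Mannich condensation of 4 (2 equiv) with 5 and morpholine in EtOH gives the Mannich base (2R)-2-methyl-1-{2,4,6-trihydroxy-3-[6-methyl-1-(morpholin-4-yl)heptyl]phenyl}butan-1-one F6; the electrophile here is an iminium ion, so no benzylic cation meets free arene. Warming F6 with 4-MeC6H4SO2H in MeCN then exchanges morpholine for sulfinate by acid-promoted elimination–addition at the benzylic carbon and returns to the route at 7.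

## Further compounds

F1 | step 5 | 1-(5,7-dihydroxy-2,2-dimethyl-3,4-dihydro-2H-chromen-8-yl)-2-methylpropan-1-one | CC(C)C(=O)c1c(O)cc(O)c2c1OC(C)(C)CC2
F2 | step 5 | (2R)-1-(5,7-dihydroxy-2,2-dimethyl-3,4-dihydro-2H-chromen-8-yl)-2-methylbutan-1-one | CC[C@@H](C)C(=O)c1c(O)cc(O)c2c1OC(C)(C)CC2
F3 | step 5 | (2R)-1-{5,7-dihydroxy-2,2-dimethyl-6-[6-methyl-1-(4-methylbenzenesulfonyl)heptyl]-3,4-dihydro-2H-chromen-8-yl}-2-methylbutan-1-one (both epimers at the sulfonyl carbon) | CC[C@@H](C)C(=O)c1c(O)c(C(CCCCC(C)C)S(=O)(=O)c3ccc(C)cc3)c(O)c2c1OC(C)(C)CC2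
F4 | step 5 | 5-hydroxy-2,2-dimethyl-8-[(2R)-2-methylbutanoyl]-6-(6-methylheptylidene)-3,4-dihydro-2H-chromen-7(6H)-one (o-quinone methide, not isolated) | CC[C@@H](C)C(=O)C1=C2OC(C)(C)CCC2=C(O)C(=CCCCCC(C)C)C1=O
F5 | step 4 | (2R)-2-methyl-1-{2,4,6-trihydroxy-3-[(1S)-6-methyl-1-[2,4,6-trihydroxy-3-(2-methylpropanoyl)phenyl]heptyl]phenyl}butan-1-one | CC[C@@H](C)C(=O)c1c(O)cc(O)c([C@@H](CCCCC(C)C)c2c(O)cc(O)c(C(=O)C(C)C)c2O)c1O
F6 | step 2 | (2R)-2-methyl-1-{2,4,6-trihydroxy-3-[6-methyl-1-(morpholin-4-yl)heptyl]phenyl}butan-1-one (both epimers at the amino carbon) | CC[C@@H](C)C(=O)c1c(O)cc(O)c(C(CCCCC(C)C)N2CCOCC2)c1O
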